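**Strategy.** The pyrrole is built, not brominated. Both ring C–N bonds (N1–C2, N1–C5) are disconnected, so that C2–C3(Br)–C4(Br)–C5 is the intact C4Br2 chain of mucobromic acid: its vinylic bromines become the two β-bromines, and its carboxyl and aldehyde carbons already carry the oxidation level of the two N-bound CBr carbons. The key step condenses ammonia with this pseudo-acid and closes the five-membered ring in one operation, giving 3,4-dibromo-5-hydroxy-1,5-dihydro-2H-pyrrol-2-one; the precursor is simply mucobromic acid and an ammonium salt. One aromatising double C–O to C–Br exchange then supplies both α-bromines, so no pyrrole C–H bond is ever brominated.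

Key step: step 1

Remark on stereochemistry: the target is achiral (no stereocentre, no stereogenic axis), so no enantiocontrol is required. Compounds 1–5 each carry one stereocentre (the carbon that becomes C5 or C2 of the ring); it is racemic throughout and is erased on aromatisation.

Remark on numbering: ammonium acetate (source of N1) and POBr3 (source of both α-bromines) are commercial reagents. They are listed under "Reagents that add atoms" and carry no compound number.

Step 1
Reactants: 1 mucobromic acid (3,4-dibromo-5-hydroxyfuran-2(5H)-one, racemic lactol form of (Z)-2,3-dibromo-4-oxobut-2-enoic acid)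
Product: 3 rac-3,4-dibromo-5-hydroxy-1,5-dihydro-2H-pyrrol-2-one, via carbinolamine acid 2 (not isolated)
Conditions: NH4OAc (3 equiv), AcOH, 60 °C
Reagents that add atoms: ammonium acetate, CC(=O)[O-].[NH4+]
Why: In acetic acid lactol 1 is in ring-chain equilibrium with (Z)-2,3-dibromo-4-oxobut-2-enoic acid, whose aldehyde adds ammonia to give carbinolamine 2 (N1–C5 bond); the Z-alkene holds this nitrogen next to the carboxyl group, so it is acylated intramolecularly with loss of water and the ring is sealed as lactam 3 (N1–C2 bond). The closest known reaction type is the condensation of γ-oxo pseudo-acids such as 2-formylbenzoic acid and the mucohalic acids with ammonia or primary amines to 5-hydroxy-γ-lactams, supported by the spontaneous lactamisation seen in reductive aminations of mucohalic acids. The one ring is closed in a 5-exo-trig mode, nitrogen attacking the carboxyl carbon. C5 of 3 is the only new stereocentre; nothing controls it, it should form racemic, and it is erased when the ring aromatises in step 2. The step needs carbonyl addition to win over addition–elimination at either vinylic C–Br (each is β to one carbonyl) and one C4 unit per nitrogen: the acidic buffer keeps free ammonia low and the substrate un-ionised (vinylic substitution on mucohalic acids is a reaction of basic media), and the excess of ammonium salt disfavours double N-alkylation.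

Step 2
Reactants: 3 rac-3,4-dibromo-5-hydroxy-1,5-dihydro-2H-pyrrol-2-one
Product: 6 2,3,4,5-tetrabromo-1H-pyrrole, via tribromolactam 4 (not isolated), via 2H-pyrrole tautomer 5 (not isolated)
Conditions: POBr3 (3 equiv), ClCH2CH2Cl, 0 to 60 °C, dark; then ice-water
Reagents that add atoms: phosphorus oxybromide (POBr3), O=P(Br)(Br)Br
Why: This is the deoxybromination of a lactam to a bromo-heteroarene, the reaction type that turns 3-pyrrolin-2-ones into 2-bromopyrroles: O-phosphorylation of the hemiaminal hydroxyl and bromide capture of the N-acyliminium ion should give 4, O-phosphorylation of its lactam carbonyl and addition–elimination of bromide should give imidoyl bromide 5, and a proton shift from the sp3 carbon to nitrogen, driven by aromatisation, should give 6 without any oxidant or electrophilic bromine source.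

Compound list
1 | mucobromic acid, 3,4-dibromo-5-hydroxyfuran-2(5H)-one (racemic lactol; ring-chain tautomer of (Z)-2,3-dibromo-4-oxobut-2-enoic acid) | OC1OC(=O)C(Br)=C1Br | starting material
2 | carbinolamine acid, (Z)-4-amino-2,3-dibromo-4-hydroxybut-2-enoic acid (racemic, not isolated) | NC(O)/C(Br)=C(Br)\C(=O)O | intermediate
3 | 3,4-dibromo-5-hydroxy-1,5-dihydro-2H-pyrrol-2-one (racemic) | O=C1NC(O)C(Br)=C1Br | intermediate
4 | tribromolactam, 3,4,5-tribromo-1,5-dihydro-2H-pyrrol-2-one (racemic, not isolated) | O=C1NC(Br)C(Br)=C1Br | intermediate
5 | 2H-pyrrole tautomer, 2,3,4,5-tetrabromo-2H-pyrrole (racemic, not isolated) | BrC1N=C(Br)C(Br)=C1Br | intermediate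
6 | 2,3,4,5-tetrabromo-1H-pyrrole (tetrabromopyrrole) | Brc1[nH]c(Br)c(Br)c1Br | target

Total step count: 2
Longest linear sequence: 2 steps (1 → 3 → 6)

Steps most likely to fail (the route has only two steps, so both are listed, the riskier first; there is no third step)

1. Step 1. Ammonia may displace a vinylic bromine by addition–elimination. Alternatively, the carbinolamine may stall as an N,O-acetal or oligomerise instead of acylating intramolecularly. The fallback sets out from 1 and comes back to the route at 3. Nitrogen would be brought in at the imide oxidation level and the hemiaminal carbon set by hydride instead of by carbonyl addition. Compound 1 would be oxidised at its masked aldehyde (Pinnick oxidation: NaClO2, NaH2PO4, H2O2, MeCN/H2O, 0 °C) to 2,3-dibromomaleic acid F1. F1 would be condensed with NH4OAc in AcOH at reflux to 2,3-dibromomaleimide F2. One imide carbonyl of F2 would then be reduced under Luche conditions (NaBH4, CeCl3·7H2O, MeOH/THF, −20 °C) to give 3.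

2. Step 2. The perbrominated pyrrole is heat- and acid-sensitive and may decompose in the warm, strongly acidic medium. The hemiaminal may also oligomerise through its N-acyliminium ion before the electron-poor lactam carbonyl is activated. The fallback sets out from 3 and comes back to the route at 6. The hemiaminal oxygen would be removed first by ionic hydrogenation (Et3SiH, TFA, CH2Cl2, 0 °C) to give 3,4-dibromo-1,5-dihydro-2H-pyrrol-2-one F3. This simple 3-pyrrolin-2-one belongs to the substrate class on which the lactam to 2-bromopyrrole exchange is established. It would be converted with POBr3 (ClCH2CH2Cl, 50 °C) into 2,3,4-tribromo-1H-pyrrole F4. The last α-bromine would then be installed by a single electrophilic bromination under cold, neutral conditions (NBS, 1 equiv, THF, −78 °C), so that the sensitive product 6 forms only at low temperature.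

Further compounds
F1 | step 1 | 2,3-dibromomaleic acid, (Z)-2,3-dibromobut-2-enedioic acid | OC(=O)/C(Br)=C(Br)\C(=O)O
F2 | step 1 | 2,3-dibromomaleimide, 3,4-dibromo-1H-pyrrole-2,5-dione | O=C1NC(=O)C(Br)=C1Br
F3 | step 2 | 3,4-dibromo-1,5-dihydro-2H-pyrrol-2-one | O=C1NCC(Br)=C1Br
F4 | step 2 | 2,3,4-tribromo-1H-pyrrole | Brc1[nH]cc(Br)c1Br
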